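The chemist planning dusk, autumn and summer has earlier closed-flask runs at different charges in hand.

| flask | starting material | remark | time |
|---|---|---|---|
| south | 0.20 M | run made earlier |  |
| north-east | 0.10 M | run made earlier |  |
| west | 0.40 M | run made earlier |  |
| dusk | 0.20 M | one stirred flow tank at steady state, fed with the mixture as stated, mean residence time 3.0 min |  |
| autumn | 0.20 M | a closed flask charged with all of it at once and left for 3.0 min | 3.0 min |
| summer | 0.20 M | a single well-mixed tank run continuously and read at steady state, 15.0 min in it on average |  |

south run (percent of the starting material charged)

| time / s | product / % | starting material / % |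
|---|---|---|
| 10.0 | 0.5 | 86.9 |
| 15.0 | 1.3 | 82.3 |
| 25.0 | 1.4 | 71.3 |
| 40.0 | 6.2 | 58.8 |
| 60.0 | 9.1 | 44.7 |
| 120 | 20.8 | 19.5 |

north-east run (percent of the starting material charged)

| time / min | product / % | starting material / % |
|---|---|---|
| 0.667 | 5.3 | 57.3 |
| 1.33 | 13.7 | 34.8 |
| 2.00 | 21.2 | 20.5 |
| 2.50 | 26.2 | 12.9 |
| 3.00 | 29.6 | 8.6 |
| 4.00 | 36.2 | 3.7 |

west run (percent of the starting material charged)

| time / min | product / % | starting material / % |
|---|---|---|
| 0.250 | 1.2 | 81.0 |
| 0.500 | 3.5 | 66.3 |
| 0.833 | 6.8 | 50.9 |
| 1.33 | 12.4 | 33.7 |
| 2.00 | 20.2 | 19.5 |
| 4.00 | 36.4 | 4.1 |

(standard deviation of a reading: 0.5 percentage points)

- order of the set-ups by the amount of product at the outlet or at the end, in percent of the starting material put in, highest first (dusk / autumn / summer)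
- amount of product at the outlet or at the end, in percent of the starting material put in, dusk
- amount of product at the outlet or at the end, in percent of the starting material put in, autumn
- amount of product at the outlet or at the end, in percent of the starting material put in, summer

- the stated concentrations are those of everything mixed, before any reaction; amounts are the same in each set-up
- what was read earlier has a scatter of 0.5 percentage points, one standard deviation
- the earlier runs were made in a closed, stirred flask

As fractions of the charge the runs coincide at equal times: at 2.00 min product reads 20.8%, 21.2% and 20.2% in south, north-east and west, so one ladder of times serves every charge.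

The lowest rung is the starting material. In the north-east run it decays with 0.822 min⁻¹, a lifetime of 1.22 min. By 4.00 min that run holds a hidden share, the fraction of the charge that is neither starting material nor product, of 60.1%. Over the last interval product gains 6.6 percentage points while starting material loses 4.9 points, so the hidden share is feeding product.

The upper rung is therefore the draining time, hidden share divided by product's rise per minute, read as 9.11 min. Autumn's 3.0 min lies between the rungs, and since the runs coincide at equal times, autumn is reckoned at the north-east reading for that time, 29.6%.

In a steady tank, product leaves at its fraction over the residence time and enters at hidden share over the draining time. Product is then the converted fraction times residence time over the sum of residence and draining times. With 7.50% starting material left in summer, this reckoning gives 57.6% there and 17.6% in dusk.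

The forecast, holding that “part of the material leaks elsewhere”, gives summer > autumn > dusk: 21.9%, 30% and 37.5% for dusk, autumn and summer. It stands below this reckoning on summer and above it on dusk.

The flask gives summer > autumn > dusk: 23.9% in dusk, 29.7% in autumn, 58.0% in summer.

    starting material → intermediate A (k = 0.00830 s⁻¹)
    starting material → intermediate B (k = 0.00520 s⁻¹)
    intermediate A → intermediate C (k = 0.00210 s⁻¹)
    intermediate C → intermediate D (k = 0.0470 s⁻¹)
    intermediate B ⇌ product (K = 11.0, k = 0.0190 s⁻¹)
    intermediate D → intermediate B (k = 0.00670 s⁻¹)

Run backwards, the balance gives a draining time of 8.90 min on the summer result, against 9.11 min from the north-east run, and 5.91 min on the dusk result. The step from intermediate A to intermediate C has a half-life of 5.5 min by that path alone, longer than any other forward half-life of the scheme. Its lifetime by that path alone, 7.94 min, is shorter than summer's mean residence time of 15.0 min and longer than the dusk mean residence time, and the dusk outlet carries intermediate A at 31.6% of the charge.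

The readings stem from a simulated flask for substances that don't exist.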